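## The problem

The target (15) is a flavonol. Its benzo ring A and pyranone ring C share the C4a–C8a bond, a 4-methoxyphenyl ring B sits on C2, O3 and O5 are free hydroxyls, and O7 carries a prenyl (3-methylbut-2-enyl) ether. There is no stereocenter, so the task is one of connectivity and of telling three oxygens apart: only O7 may be alkylated. The prenyl aryl ether is the fragile group. Protic and Lewis acids ionise it, its olefin is saturated under the hydrogenation that removes benzyl ethers, and heat can move it to carbon by Claisen rearrangement. The 3-hydroxypyranone enol is oxidised in base under air, and ring C opens in hot alkali. Ring A is a 1,3,5-trioxygenated benzene with a carbon substituent wedged between two oxygens, which is awkward to reach by electrophilic acylation while controlling which oxygen stays free. The enabling feature is that C8a (bearing O1) and C4a (bearing the acyl carbon C4) are neighbours on ring A, with the C5 oxygen directly beside C4a. That is the arrangement left when a carboxylate adds to a 3-alkoxyaryne and its acyl group then moves to the adjacent carbon.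

## Retrosynthesis

**O7–prenyl bond.** The first cut removes the prenyl group, 15 ⇒ kaempferide 14 plus prenyl bromide. Placing this bond last keeps the allylic ether away from every acidic, reductive or organometallic step. The forward reaction must alkylate O7 in the presence of O3 and O5. It can rely on O7 being the most acidic hydroxyl (a vinylogous acid para to the C4 carbonyl), while O3 and O5 are hydrogen-bonded to that carbonyl.

**Three O–benzyl bonds.** 14 ⇒ tribenzyl ether 13. Benzyl is chosen for all three oxygens because it should survive butyllithium at low temperature, fluoride at 125 °C, amide base and catalytic sulfonic acid, and is removed in one neutral step. Using the same group on O5 and O7 also keeps the ring A building block symmetric.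

**Ring C (O1–C2, then C2–C3).** 13 ⇒ 1,3-diketone 12 by cyclodehydration, 12 ⇒ aryl ester 11 by a Baker–Venkataraman acyl shift, and 11 ⇒ o-hydroxyaryl ketone 9 plus 4-methoxybenzoyl chloride 10. This is preferred to a chalcone with oxidative closure because the C3 oxygen already sits on the ketone side chain as a benzyl ether, so no oxidation is needed. Chalcones with an oxygen at C6' also tend to divert to aurones under oxidative closure. Ketone 9 holds all of ring A and C3–C4, and its only free hydroxyl is the one that becomes O1.

**C8a–O1 and C4a–C4 (key disconnection).** 9 ⇒ silylaryl triflate 6 plus 2-(benzyloxy)acetic acid 7, through aryne 8. Both bonds at the ring A/ring C junction form in one operation. The mechanism places oxygen and acyl on adjacent carbons, and the new phenol is the only unprotected oxygen. The neighbouring options are Friedel–Crafts or Hoesch acylation of a phloroglucinol ether. These would need Lewis acids that strip benzyl ethers, and a separate step to decide which oxygen is free. The forward reaction must add the carboxylate at the aryne carbon remote from the flanking benzyloxy group and transfer the acyl group before the aryl anion is protonated.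

**Aryne precursor.** 6 ⇒ lithium phenoxide 5 (O–S bond) ⇒ aryllithium 4 (C–Si bond by retro-Brook shift) ⇒ silyl ether 3 ⇒ bromophenol 2 ⇒ 3,5-bis(benzyloxy)phenol 1 (C–Br bond). The two ortho positions of 1 are equivalent, so only attack at C4, between the two ethers, competes in the bromination.

## Roads not taken

**Alternative 1:** Ring C is cut at O1–C8a. The precursor is diketone A2, built from a 2,6-difluoro-4-(prenyloxy)benzoyl unit and an α-(methoxymethoxy) anisyl ketone. In the key step its enolate oxygen displaces one of two equivalent ortho fluorides to give fluoroflavone A1.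
- Merits: the ring closure is regiochemically unambiguous, and the prenyl group goes onto a single phenol early, so O7 selectivity is never in question. In this respect it is better than the chosen plan.
- Weak points: the remaining C5 fluoride must be exchanged for oxygen by a hard nucleophile on a chromone that is itself electrophilic at C2. The methoxymethyl group at O3 then has to be removed with acid in the presence of the acid-labile prenyl ether.
- Comparison: the chosen plan carries all ring A oxygens from the start, needs no C–F to C–O exchange, and frees the hydroxyls by hydrogenolysis before any prenyl group is present.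

**Alternative 2:** The cut is on both sides of C4. Aryl iodide A4, carbon monoxide and the enolate of α-alkoxy ketone A5 are joined under Pd(OAc)2/bisphosphine catalysis to give the racemic tris-MOM diketone A3. Acid would then remove the acetals and close ring C.
- Merits: this is the shortest and most convergent route, and the prenyl group is again placed unambiguously. It is ahead of the chosen plan in step count and in O7 selectivity.
- Weak points: the aryl iodide is flanked by two ortho alkoxy groups, which slows CO insertion and capture of the acyl palladium. Direct α-arylation and O-acylation compete. An aryl prenyl ether is an allylic electrophile that zerovalent palladium can ionise. The last step exposes that ether to the acid needed for three acetals.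
- Comparison: the chosen plan is longer, but it uses a metal-free key step and never exposes the prenyl ether to palladium or acid.

**Alternative 3:** Ring A itself is cut at C4a–C5. The C6 carbanion of cinnamoyl triketo ester A7 attacks the ester carbonyl in a biomimetic Claisen condensation to give chalcone A6.
- Merits: the aromatic ring is built from an acyclic chain with no protecting groups, which the chosen plan, starting from a preformed arene, cannot match.
- Weak points: the tetracarbonyl chain is hard to make and handle. Aldol folding to a resorcylate competes with Claisen folding, and the enone is a Michael acceptor for its own enolates. A6 still lacks the C3 oxygen, and oxidative closure of a chalcone with a free C6' hydroxyl favours aurones, so protection steps return. The O7 selectivity problem also remains.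
- Comparison: the chosen plan brings O3 in with the acid component and has the three oxygens already differentiated after the key step.

Key step: step 4

Assumption: compounds 1, 7 and 10 are taken as commercial; the target has no stereocenter, and the only stereocenter on the route (C2 of diketone 12) is racemic and is erased in step 7.

## Route

Step 1
Reactants: 1 3,5-bis(benzyloxy)phenol
Product: 2 2-bromo-3,5-bis(benzyloxy)phenol
Conditions: NBS (1.0 equiv), i-Pr2NH (cat.), CH2Cl2, −78 to 0 °C
Reagents that add atoms: N-bromosuccinimide, O=C1CCC(=O)N1Br
Why: Amine-mediated ortho-selective electrophilic bromination of a phenol; the hydrogen-bonded N-bromoamine delivers bromine next to the hydroxyl, and the symmetry of 1 makes both ortho positions the same.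

Step 2
Reactants: 2 2-bromo-3,5-bis(benzyloxy)phenol
Product: 3 [3,5-bis(benzyloxy)-2-bromophenoxy]trimethylsilane
Conditions: HMDS, THF, reflux; concentrate
Reagents that add atoms: hexamethyldisilazane, C[Si](C)(C)N[Si](C)(C)C
Why: O-Silylation of a phenol with a silazane; ammonia is the only by-product, so the crude silyl ether can be used after evaporation.

Step 3
Reactants: 3 [3,5-bis(benzyloxy)-2-bromophenoxy]trimethylsilane
Product: 6 3,5-bis(benzyloxy)-2-(trimethylsilyl)phenyl trifluoromethanesulfonate, via aryllithium 4 (not isolated), via lithium phenoxide 5 (not isolated)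
Conditions: n-BuLi, THF, −100 to −78 °C; then Tf2O, −78 °C to rt
Reagents that add atoms: trifluoromethanesulfonic anhydride, O=S(=O)(OS(=O)(=O)C(F)(F)F)C(F)(F)F
Why: Bromine–lithium exchange is faster than benzylic deprotonation at this temperature; aryllithium 4 undergoes the 1,3 O-to-C silyl shift (retro-Brook rearrangement) to phenoxide 5, which is trapped by O-triflation.

Step 4
Reactants: 6 3,5-bis(benzyloxy)-2-(trimethylsilyl)phenyl trifluoromethanesulfonate, 7 2-(benzyloxy)acetic acid
Product: 9 2-(benzyloxy)-1-[2,4-bis(benzyloxy)-6-hydroxyphenyl]ethan-1-one, via aryne 8 (not isolated)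
Conditions: 6 (1.3 equiv), 7 (1.0 equiv), CsF (4 equiv), THF, 125 °C, sealed tube; aq. NH4Cl
Reagents that add atoms: none
Why: Fluoride attacks the silicon of 6 and triflate leaves, giving 3,5-bis(benzyloxy)benzyne 8; the cesium carboxylate of 7 adds to the aryne carbon meta to the flanking benzyloxy group (the future C8a), because the triple bond is distorted toward attack there and the resulting aryl anion lies ortho to the inductively withdrawing oxygen. That anion (the future C4a) attacks the carbonyl of the newly formed aryl ester through a four-membered alkoxide, which opens by C–O cleavage to the ortho-acyl phenoxide, so oxygen ends on C8a and the acyl carbon C4 on C4a, between the new phenol and the C5 ether. The closest known reaction type is the fluoride-induced insertion of arynes into the C–O bond of carboxylic acids at elevated temperature, which gives o-hydroxyaryl ketones (formally an intermolecular anionic Fries shift). No ring remains closed in the product and no stereocenter is formed. Two selectivities are needed: the regiochemistry of addition, secured by the 3-benzyloxy group, and acyl transfer ahead of protonation of the aryl anion, secured by aprotic THF, excess CsF that binds HF as bifluoride, and the high temperature. The phenoxide of 9 is chelated to the ketone, which should hold back a second O-arylation by 8.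

Step 5
Reactants: 9 2-(benzyloxy)-1-[2,4-bis(benzyloxy)-6-hydroxyphenyl]ethan-1-one, 10 4-methoxybenzoyl chloride
Product: 11 3,5-bis(benzyloxy)-2-[2-(benzyloxy)acetyl]phenyl 4-methoxybenzoate
Conditions: Et3N, DMAP (cat.), CH2Cl2, 0 °C to rt
Reagents that add atoms: none
Why: DMAP-catalysed O-acylation of the chelated phenol with an aroyl chloride; the only free hydroxyl in 9 is the one to be acylated.

Step 6
Reactants: 11 3,5-bis(benzyloxy)-2-[2-(benzyloxy)acetyl]phenyl 4-methoxybenzoate
Product: 12 rac-2-(benzyloxy)-1-[2,4-bis(benzyloxy)-6-hydroxyphenyl]-3-(4-methoxyphenyl)propane-1,3-dione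
Conditions: LiN(SiMe3)2 (3 equiv), THF, −78 to 0 °C; 1 M HCl
Reagents that add atoms: none
Why: Baker–Venkataraman rearrangement: the ketone enolate attacks the neighbouring aryl ester through a six-membered transition state and the aroyl group moves from oxygen to C3; the new C2 stereocenter of 12 is racemic, labile by enolisation and removed in step 7.

Step 7
Reactants: 12 rac-2-(benzyloxy)-1-[2,4-bis(benzyloxy)-6-hydroxyphenyl]-3-(4-methoxyphenyl)propane-1,3-dione
Product: 13 3,5,7-tris(benzyloxy)-2-(4-methoxyphenyl)-4H-chromen-4-one
Conditions: p-TsOH·H2O (cat.), toluene, 90 °C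
Reagents that add atoms: none
Why: Acid-catalysed cyclodehydration of an o-hydroxyaryl 1,3-diketone: the phenol adds to the anisyl ketone (6-exo-trig hemiketal) and loss of water gives the aromatic pyranone; catalytic sulfonic acid in toluene should spare the benzyl ethers.

Step 8
Reactants: 13 3,5,7-tris(benzyloxy)-2-(4-methoxyphenyl)-4H-chromen-4-one
Product: 14 3,5,7-trihydroxy-2-(4-methoxyphenyl)-4H-chromen-4-one (kaempferide)
Conditions: H2 (1 atm), 10% Pd/C, THF–MeOH, rt
Reagents that add atoms: none
Why: Catalytic hydrogenolysis of three benzyl ethers; the tetrasubstituted, conjugated C2=C3 bond of a flavonol and the aryl methyl ether are not touched at ambient pressure and temperature.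

Step 9
Reactants: 14 3,5,7-trihydroxy-2-(4-methoxyphenyl)-4H-chromen-4-one (kaempferide)
Product: 15 3,5-dihydroxy-2-(4-methoxyphenyl)-7-[(3-methylbut-2-en-1-yl)oxy]-4H-chromen-4-one
Conditions: prenyl bromide (1.05 equiv), K2CO3 (1.1 equiv), DMF, 0 °C to rt, argon
Reagents that add atoms: 1-bromo-3-methylbut-2-ene (prenyl bromide), CC(C)=CCBr
Why: Williamson etherification under acidity control: O7–H is the most acidic hydroxyl, while O3–H and O5–H are hydrogen-bonded to the C4 carbonyl, so one equivalent of weak base and of the allylic bromide should alkylate O7 only.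

## Compound list

1 | 3,5-bis(benzyloxy)phenol | Oc1cc(OCc2ccccc2)cc(OCc2ccccc2)c1 | starting material
2 | 2-bromo-3,5-bis(benzyloxy)phenol | Oc1cc(OCc2ccccc2)cc(OCc2ccccc2)c1Br | intermediate
3 | [3,5-bis(benzyloxy)-2-bromophenoxy]trimethylsilane | C[Si](C)(C)Oc1cc(OCc2ccccc2)cc(OCc2ccccc2)c1Br | intermediate
4 | [2,4-bis(benzyloxy)-6-(trimethylsilyloxy)phenyl]lithium | [Li]c1c(O[Si](C)(C)C)cc(OCc2ccccc2)cc1OCc1ccccc1 | intermediate
5 | lithium 3,5-bis(benzyloxy)-2-(trimethylsilyl)phenoxide | [Li+].[O-]c1cc(OCc2ccccc2)cc(OCc2ccccc2)c1[Si](C)(C)C | intermediate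
6 | 3,5-bis(benzyloxy)-2-(trimethylsilyl)phenyl trifluoromethanesulfonate | C[Si](C)(C)c1c(OCc2ccccc2)cc(OCc2ccccc2)cc1OS(=O)(=O)C(F)(F)F | intermediate
7 | 2-(benzyloxy)acetic acid | O=C(O)COCc1ccccc1 | starting material
8 | 3,5-bis(benzyloxy)benzyne (3,5-bis(benzyloxy)-1,2-didehydrobenzene) | C1#CC(OCc2ccccc2)=CC(OCc2ccccc2)=C1 | intermediate
9 | 2-(benzyloxy)-1-[2,4-bis(benzyloxy)-6-hydroxyphenyl]ethan-1-one | O=C(COCc1ccccc1)c1c(O)cc(OCc2ccccc2)cc1OCc1ccccc1 | intermediate
10 | 4-methoxybenzoyl chloride | COc1ccc(C(=O)Cl)cc1 | starting material
11 | 3,5-bis(benzyloxy)-2-[2-(benzyloxy)acetyl]phenyl 4-methoxybenzoate | COc1ccc(C(=O)Oc2cc(OCc3ccccc3)cc(OCc3ccccc3)c2C(=O)COCc2ccccc2)cc1 | intermediate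
12 | rac-2-(benzyloxy)-1-[2,4-bis(benzyloxy)-6-hydroxyphenyl]-3-(4-methoxyphenyl)propane-1,3-dione | COc1ccc(C(=O)C(OCc2ccccc2)C(=O)c2c(O)cc(OCc3ccccc3)cc2OCc2ccccc2)cc1 | intermediate
13 | 3,5,7-tris(benzyloxy)-2-(4-methoxyphenyl)-4H-chromen-4-one | COc1ccc(-c2oc3cc(OCc4ccccc4)cc(OCc4ccccc4)c3c(=O)c2OCc2ccccc2)cc1 | intermediate
14 | 3,5,7-trihydroxy-2-(4-methoxyphenyl)-4H-chromen-4-one (kaempferide) | COc1ccc(-c2oc3cc(O)cc(O)c3c(=O)c2O)cc1 | intermediate
15 | 3,5-dihydroxy-2-(4-methoxyphenyl)-7-[(3-methylbut-2-en-1-yl)oxy]-4H-chromen-4-one | COc1ccc(-c2oc3cc(OCC=C(C)C)cc(O)c3c(=O)c2O)cc1 | target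

## Step count and risk

Total step count: 9. Longest linear sequence: 9 steps (1 to 15); 7 and 10 enter as purchased materials.

**Step 4 (key step).** The aryl anion may be quenched before it reaches the ester carbonyl, either by external protonation or by internal proton transfer from the acidic O–CH2–C=O position. That would give O-arylation without the acyl shift. A second arylation of the product phenoxide by excess aryne could also erode the outcome. Fallback: the C4a–C4 bond is made by acylation of an aryllithium.
- Bromophenol 2 is protected with MOMCl/i-Pr2NEt to give 1,5-bis(benzyloxy)-2-bromo-3-(methoxymethoxy)benzene F1.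
- Acid 7 is converted through its acid chloride into 2-(benzyloxy)-N-methoxy-N-methylacetamide F2.
- Bromine–lithium exchange on F1 (n-BuLi, THF, −78 °C) and addition to F2 gives 2-(benzyloxy)-1-[2,4-bis(benzyloxy)-6-(methoxymethoxy)phenyl]ethan-1-one F3.
- Mild HCl in MeOH/THF removes the acetal ortho to the ketone and returns to the route at 9.

**Step 9.** Over-alkylation at O3 after the first ether has formed, or C-alkylation at C6/C8 of the electron-rich phenoxide, would lower selectivity for O7. Fallback: O7 is differentiated through esters.
- Kaempferide 14 is peracetylated (Ac2O, pyridine) to 2-(4-methoxyphenyl)-4-oxo-4H-chromene-3,5,7-triyl triacetate F4.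
- The most labile 7-acetate is removed with PhSH/imidazole in NMP at 0 °C to give 7-hydroxy-2-(4-methoxyphenyl)-4-oxo-4H-chromene-3,5-diyl diacetate F5.
- A Mitsunobu reaction with 3-methylbut-2-en-1-ol (PPh3, DIAD, THF) gives 2-(4-methoxyphenyl)-7-[(3-methylbut-2-en-1-yl)oxy]-4-oxo-4H-chromene-3,5-diyl diacetate F6.
- K2CO3 in MeOH at 0 °C removes both acetates and returns to the route at 15.

**Step 1.** Bromination could occur at C4, between the two benzyloxy groups, or twice on the highly activated ring, giving an isomer that cannot undergo the silyl shift. Fallback: the silyl group is introduced by directed ortho-metalation, with no bromide.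
- Phenol 1 and isopropyl isocyanate give 3,5-bis(benzyloxy)phenyl N-isopropylcarbamate F7.
- In situ N-silylation (TMSOTf, TMEDA), ortho-lithiation (n-BuLi, TMEDA, Et2O, −78 °C) and TMSCl give 3,5-bis(benzyloxy)-2-(trimethylsilyl)phenyl N-isopropylcarbamate F8.
- Carbamate cleavage with Et2NH/DBU in MeCN and triflation of the phenoxide with PhNTf2 in the same flask returns to the route at 6, replacing steps 1 to 3.

**Step 6.** The O-to-C acyl shift onto a hindered, α-oxygenated enolate may be slow, so ester cleavage back to 9 or benzyl migration within the α-benzyloxy enolate could take over. Fallback: an Allan–Robinson condensation.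
- Acid chloride 10 and sodium 4-methoxybenzoate give 4-methoxybenzoic anhydride F9.
- Ketone 9 is heated with F9 and sodium 4-methoxybenzoate at about 170 °C, followed by brief treatment with ethanolic KOH.
- This gives the flavone directly and returns to the route at 13, bypassing 11 and 12.

## Further compounds

F1 | step 4 | 1,5-bis(benzyloxy)-2-bromo-3-(methoxymethoxy)benzene | COCOc1cc(OCc2ccccc2)cc(OCc2ccccc2)c1Br
F2 | step 4 | 2-(benzyloxy)-N-methoxy-N-methylacetamide | CON(C)C(=O)COCc1ccccc1
F3 | step 4 | 2-(benzyloxy)-1-[2,4-bis(benzyloxy)-6-(methoxymethoxy)phenyl]ethan-1-one | COCOc1cc(OCc2ccccc2)cc(OCc2ccccc2)c1C(=O)COCc1ccccc1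
F4 | step 9 | 2-(4-methoxyphenyl)-4-oxo-4H-chromene-3,5,7-triyl triacetate | COc1ccc(-c2oc3cc(OC(C)=O)cc(OC(C)=O)c3c(=O)c2OC(C)=O)cc1
F5 | step 9 | 7-hydroxy-2-(4-methoxyphenyl)-4-oxo-4H-chromene-3,5-diyl diacetate | COc1ccc(-c2oc3cc(O)cc(OC(C)=O)c3c(=O)c2OC(C)=O)cc1
F6 | step 9 | 2-(4-methoxyphenyl)-7-[(3-methylbut-2-en-1-yl)oxy]-4-oxo-4H-chromene-3,5-diyl diacetate | COc1ccc(-c2oc3cc(OCC=C(C)C)cc(OC(C)=O)c3c(=O)c2OC(C)=O)cc1
F7 | step 1 | 3,5-bis(benzyloxy)phenyl N-isopropylcarbamate | CC(C)NC(=O)Oc1cc(OCc2ccccc2)cc(OCc2ccccc2)c1
F8 | step 1 | 3,5-bis(benzyloxy)-2-(trimethylsilyl)phenyl N-isopropylcarbamate | CC(C)NC(=O)Oc1cc(OCc2ccccc2)cc(OCc2ccccc2)c1[Si](C)(C)C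
F9 | step 6 | 4-methoxybenzoic anhydride | COc1ccc(C(=O)OC(=O)c2ccc(OC)cc2)cc1
A1 | alternative 1 | 5-fluoro-3-(methoxymethoxy)-2-(4-methoxyphenyl)-7-[(3-methylbut-2-en-1-yl)oxy]-4H-chromen-4-one | COCOc1c(-c2ccc(OC)cc2)oc2cc(OCC=C(C)C)cc(F)c2c1=O
A2 | alternative 1 | rac-1-{2,6-difluoro-4-[(3-methylbut-2-en-1-yl)oxy]phenyl}-2-(methoxymethoxy)-3-(4-methoxyphenyl)propane-1,3-dione | COCOC(C(=O)c1ccc(OC)cc1)C(=O)c1c(F)cc(OCC=C(C)C)cc1F
A3 | alternative 2 | rac-1-{2,6-bis(methoxymethoxy)-4-[(3-methylbut-2-en-1-yl)oxy]phenyl}-2-(methoxymethoxy)-3-(4-methoxyphenyl)propane-1,3-dione | COCOC(C(=O)c1ccc(OC)cc1)C(=O)c1c(OCOC)cc(OCC=C(C)C)cc1OCOC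
A4 | alternative 2 | 2-iodo-1,3-bis(methoxymethoxy)-5-[(3-methylbut-2-en-1-yl)oxy]benzene | COCOc1cc(OCC=C(C)C)cc(OCOC)c1I
A5 | alternative 2 | 2-(methoxymethoxy)-1-(4-methoxyphenyl)ethan-1-one | COCOCC(=O)c1ccc(OC)cc1
A6 | alternative 3 | (E)-3-(4-methoxyphenyl)-1-(2,4,6-trihydroxyphenyl)prop-2-en-1-one | COc1ccc(/C=C/C(=O)c2c(O)cc(O)cc2O)cc1
A7 | alternative 3 | methyl (E)-9-(4-methoxyphenyl)-3,5,7-trioxonon-8-enoate | COC(=O)CC(=O)CC(=O)CC(=O)/C=C/c1ccc(OC)cc1
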